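The route rests on one disconnection: break C1–C10 of the furanone-bridged ten-membered ring and rejoin C3–C8. C10 (quaternary; methyl and ring oxygen) is bonded to C1 and faces C3 across the bridging oxygen, so the 11-oxabicyclo[6.2.1]undecane core maps onto a cis-fused 2-methyl-7a-vinyl-tetrahydrobenzofuran-3a-ol on the carvone ring, with C3 and C8 at the ring fusion. Its potassium alkoxide should undergo an anionic oxy-Cope shift that forms C1–C10, cleaves C3–C8, expands the six-membered ring to ten, closes the bridging dihydrofuran and sets C10; the C8 enolate is oxidised in the same flask to place the C9 hydroxyl. (S)-Carvone supplies C7.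

Key step: step 13

Assumption and numbering: the target is made exactly as drawn, (6S,7S,8S,9R,10R,11R) with a cis-fused 6,7-lactone. Target (germacrane) numbers are used for every compound: carvone C1, C2, C3, C4, C5, C6, C10 become C3, C4, C5, C6, C7, C8, C12; C14 is the methyl on C10, C15 the methyl on C4.

Design points:
- A vinyl nucleophile adds to the carvone enone trans to the C7 substituent, which would give the wrong C3 and hence the wrong C10. The enone is therefore epoxidised first, so that addition occurs anti to the oxirane (steps 3, 5, 6).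
- The isopropenyl methyl cannot be oxidised selectively late, so C12 is oxygenated in step 1. C11 is set at the end under reagent control.
- In the rearrangement substrate O6 carries TBDPS, because a small silyl group 1,3-syn to the C8 alkoxide would migrate. O6 cannot be left free, because a C6 alkoxide would form a second oxy-Cope array with the side-chain alkene.
- The enolate is oxidised in the flask, because re-enolising the ketone could not distinguish C7 from C9.

Step 1
Reactants: 1 (S)-(+)-carvone
Product: 2 10-hydroxycarvone
Conditions: SeO2 (0.5 equiv), t-BuOOH (70% aq), CH2Cl2, 23 °C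
Reagents that add atoms: tert-butyl hydroperoxide, CC(C)(C)OO
Why: Allylic hydroxylation with SeO2 (ene reaction, then [2,3] shift) takes the methyl group of the electron-rich 1,1-disubstituted alkene and leaves the deactivated enone alkene alone; no stereocentre is made and C7 is untouched.

Step 2
Reactants: 2 10-hydroxycarvone
Product: 3 10-(tert-butyldiphenylsilyloxy)carvone
Conditions: TBDPSCl, imidazole, DMF, 23 °C
Reagents that add atoms: tert-butyl(chloro)diphenylsilane, CC(C)(C)[Si](Cl)(c1ccccc1)c1ccccc1
Why: Silyl ether formation at the primary alcohol; TBDPS is chosen because it has to outlast hydride, organomagnesium, oxidant and KH steps until step 18.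

Step 3
Reactants: 3 10-(tert-butyldiphenylsilyloxy)carvone
Product: 4 4,5-epoxy ketone
Conditions: H2O2 (30% aq), NaOH, MeOH, 0 °C
Reagents that add atoms: hydrogen peroxide, OO
Why: Weitz–Scheffer epoxidation of the enone, in which hydroperoxide adds to C5 from the face away from the C7 substituent so that the oxirane forms trans to it, and C4 becomes sp3 as the facial course of step 5 requires.

Step 4
Reactants: 4 4,5-epoxy ketone
Product: 6 hydroxy epoxy ketone (OH on C8), via lithium enolate 5 (not isolated)
Conditions: LiHMDS, THF, −78 °C; 2-(phenylsulfonyl)-3-phenyloxaziridine; AcOH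
Reagents that add atoms: 2-(phenylsulfonyl)-3-phenyloxaziridine, O=S(=O)(N1OC1c1ccccc1)c1ccccc1
Why: Enolate α-hydroxylation with an N-sulfonyloxaziridine, where only C8 can be enolised and oxygen should enter anti to the neighbouring C7 substituent; this configuration is of no consequence because C8 becomes a ketone in step 7.

Step 5
Reactants: 6 hydroxy epoxy ketone (OH on C8); 7 vinylmagnesium bromide
Product: 8 3-vinyl epoxy diol
Conditions: 7 (3 equiv), THF, −78 to −20 °C; aq NH4Cl
Reagents that add atoms: none
Why: Grignard 1,2-addition to the α,β-epoxy ketone after deprotonation of the C8 hydroxyl; with C4 sp3 the carbonyl is no longer part of an enone, and attack anti to the oxirane C–O bond and to the magnesium-bound C8 oxygen puts the vinyl group cis to the C7 side chain and the C3 oxygen trans to it.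

Step 6
Reactants: 8 3-vinyl epoxy diol
Product: 9 3-vinyl cyclohexene diol
Conditions: Cp2TiCl2 (2.5 equiv), Zn dust, THF, 23 °C; then 8
Reagents that add atoms: none
Why: Epoxide deoxygenation by Cp2TiCl (trivalent titanium), in which homolysis of the C4–O bond gives the tertiary radical, a second titanium traps it and the C5 titanoxy group is eliminated, restoring C4=C5 and leaving the C3 carbinol and its configuration intact.

Step 7
Reactants: 9 3-vinyl cyclohexene diol
Product: 10 8-keto tertiary alcohol
Conditions: IBX, DMSO, 23 °C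
Reagents that add atoms: none
Why: IBX oxidation takes the secondary C8 alcohol to the ketone without glycol cleavage and cannot touch the tertiary C3 alcohol.

Step 8
Reactants: 10 8-keto tertiary alcohol; 11 1-propynylmagnesium bromide
Product: 12 3-vinyl-8-propynyl diol
Conditions: 11 (3 equiv), THF, −78 to 0 °C; aq NH4Cl
Reagents that add atoms: none
Why: Alkynyl Grignard addition to the α-hydroxy ketone after deprotonation of O3, in which the upper face of C8 is screened by the vinyl group on quaternary C3 and by the C7 side chain, so the alkyne enters from below and ends cis to the C3 oxygen, with the new C8 hydroxyl cis to vinyl and side chain.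

Step 9
Reactants: 12 3-vinyl-8-propynyl diol
Product: 14 6-enone diol, via C6 tert-butyl peroxide 13 (not isolated)
Conditions: Rh2(cap)4 (dirhodium tetracaprolactamate, 1 mol %), t-BuOOH (70% aq), ClCH2CH2Cl, 40 °C
Reagents that add atoms: tert-butyl hydroperoxide, CC(C)(C)OO
Why: Radical allylic oxidation with Rh2(cap)4 and t-BuOOH, in which the ring methylene C6 next to the trisubstituted alkene is the weakest accessible C–H bond (C3 is quaternary) and the mixed peroxide collapses to the enone; a chromium-free oxidant is needed because chromium reagents would transpose the tertiary vinyl carbinol.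

Step 10
Reactants: 14 6-enone diol
Product: 16 3,6,8-triol, via diethylboron chelate 15 (not isolated)
Conditions: Et2BOMe, THF/MeOH (4:1), −78 °C; NaBH4; AcOH, MeOH co-evaporation
Reagents that add atoms: none
Why: Narasaka–Prasad reduction, in which the C8 hydroxyl and the C6 carbonyl are tied in a diethylboron chelate and external hydride gives the 1,3-syn diol, so that C6–OH is cis to C8–OH and to the C7 side chain; 1,2-reduction is expected because the β-carbon C4 is fully substituted.

Step 11
Reactants: 16 3,6,8-triol
Product: 17 6-O-TBDPS diol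
Conditions: TBDPSCl, imidazole, DMAP (10 mol %), DMF, 40 °C
Reagents that add atoms: tert-butyl(chloro)diphenylsilane, CC(C)(C)[Si](Cl)(c1ccccc1)c1ccccc1
Why: Silylation of the only secondary alcohol while the two tertiary alcohols stay free; the bulky TBDPS group is used because a small silyl group 1,3-syn to the C8 alkoxide would transfer to it in step 13.

Step 12
Reactants: 17 6-O-TBDPS diol
Product: 18 cis-fused 2-methyl-7a-vinyl-tetrahydrobenzofuran-3a-ol
Conditions: Ph3PAuNTf2 (3 mol %), 4 Å MS, CH2Cl2, 0 °C; Et3N quench, Et3N-treated silica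
Reagents that add atoms: none
Why: Gold-catalysed 5-endo-dig hydroalkoxylation (cycloisomerisation) of the homopropargylic alcohol, in which the monovalent gold π-acid activates the alkyne, O3 adds at C10 and protodeauration gives the 2-methyl-2,3-dihydrofuran, cis-fused because O3 and C9 are already cis; the acid-labile hydroxy enol ether is kept basic.

Step 13
Reactants: 18 cis-fused 2-methyl-7a-vinyl-tetrahydrobenzofuran-3a-ol
Product: 21 9-hydroxy bridged cyclodecadienone, via potassium alkoxide 19 (not isolated), via potassium enolate 20 (not isolated)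
Conditions: KH (1.2 equiv), 18-crown-6, THF, 0 °C; then −78 °C, 2-(phenylsulfonyl)-3-phenyloxaziridine; AcOH
Reagents that add atoms: 2-(phenylsulfonyl)-3-phenyloxaziridine, O=S(=O)(N1OC1c1ccccc1)c1ccccc1
Why: Proposed new method: KH and 18-crown-6 give the naked alkoxide 19, whose 3-oxido-1,5-diene C1=C2–C3–C8(O−)–C9=C10 should undergo a charge-accelerated [3,3] shift through a boat array spanned by the ring oxygen between C3 and C10 (a 7-oxanorbornane-like geometry); the closest known reaction type is the anionic oxy-Cope ring expansion of 1,2-dialkenylcycloalkanols (six- to ten-membered), here with one alkene inside a dihydrofuran, and because that ring π bond is poorly aligned with the breaking C3–C8 bond the shift is expected to be asynchronous, merging in the limit into C3–C8 heterolysis and 5-exo addition of C1 to C10 of the transient β-alkoxy enone, which gives the same bond. The five-membered ring (O, C3, C2, C1, C10) closes by the C1–C10 bond itself, 5-exo-trig with respect to C9=C10, while the ten-membered carbocycle is not closed end to end but arises by four-atom expansion of the cyclohexene when C3–C8 breaks, the ring alkene surviving as the Z C4=C5 bond. C10 is set by suprafacial transfer from C3, since the cis ring fusion holds the vinyl group over one face of the dihydrofuran only (10S), and C9 is set when the oxaziridine meets enolate 20 on its outer face, anti to the new C1–C10 bond (9S). The step needs C1 and not C5 to bond to C10, and the tight pathway to outrun free dissociation; the rotating vinyl π bond can align with the breaking bond whereas the C4=C5 π bond is held with that bond near its nodal plane, and 18-crown-6 with low temperature favours the charge-accelerated shift. Side reactions are limited by the substrate: the bulky TBDPS group on O6 resists 1,3-syn silyl transfer to the alkoxide, the side-chain alkene sits on the face opposite C10, and oxidation in the same flask consumes the enolate before it can expel the C10 oxygen.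

Step 14
Reactants: 21 9-hydroxy bridged cyclodecadienone
Product: 22 9-O-TES ketone
Conditions: TESOTf, 2,6-lutidine, CH2Cl2, −78 °C
Reagents that add atoms: triethylsilyl trifluoromethanesulfonate, CC[Si](CC)(CC)OS(=O)(=O)C(F)(F)F
Why: Silylation of the hindered secondary C9 alcohol with a silyl triflate and a hindered base, which keeps O9 from being oxidised in step 15 and from competing with O8 in step 17.

Step 15
Reactants: 22 9-O-TES ketone
Product: 24 furanone ketone, via C1 tert-butyl peroxide 23 (not isolated)
Conditions: Rh2(cap)4 (1 mol %), t-BuOOH (70% aq), CH2Cl2, 23 °C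
Reagents that add atoms: tert-butyl hydroperoxide, CC(C)(C)OO
Why: Allylic oxidation as in step 9, in which C1–H, allylic to the dienol ether, is the weakest C–H bond, the mixed peroxide should form at C1 (C3 is fully substituted, C5 is screened by the C6 silyl ether) and loses tert-butanol to give the vinylogous ester, the 3(2H)-furanone, which also removes the acid-labile enol ether.

Step 16
Reactants: 24 furanone ketone
Product: 25 8-alcohol
Conditions: NaBH4, MeOH/CH2Cl2, −40 °C
Reagents that add atoms: none
Why: Borohydride reduction of the saturated C8 ketone, the vinylogous ester carbonyl C1 being far less electrophilic; hydride should add to the outer face of the ring ketone (carbonyl turned away from C3, as it is left by the rearrangement), which gives the 8S alcohol with O8 trans to O9 and cis to the C7 side chain.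

Step 17
Reactants: 25 8-alcohol; 26 angelic acid
Product: 28 8-angelate, via mixed anhydride 27 (not isolated)
Conditions: 26, 2,4,6-trichlorobenzoyl chloride, Et3N, toluene, 23 °C; then 25, 80 °C
Reagents that add atoms: none
Why: Yamaguchi-type esterification through the mixed anhydride, run without DMAP so that the hindered C8 alcohol is acylated with retention and the Z geometry of the angelate is not isomerised to the tiglate.

Step 18
Reactants: 28 8-angelate
Product: 29 6,9,12-triol
Conditions: TBAF, AcOH (1:1), THF, 23 °C
Reagents that add atoms: none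
Why: Fluoride desilylation removes both TBDPS ethers and the TES ether in one operation, the acetic acid buffer being there to prevent migration or loss of the angelate.

Step 19
Reactants: 29 6,9,12-triol
Product: 30 11,13-epoxy triol
Conditions: Ti(OiPr)4, D-(−)-diethyl tartrate, t-BuOOH, 4 Å MS, CH2Cl2, −20 °C
Reagents that add atoms: tert-butyl hydroperoxide, CC(C)(C)OO
Why: Sharpless asymmetric epoxidation of the 2-substituted allylic alcohol, in which the D-(−)-tartrate complex delivers oxygen under reagent control to the face needed for C11 of the target; the other alkenes are spared because C4=C5 is part of the electron-poor furanone dienone and the angelate is an enoate.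

Step 20
Reactants: 30 11,13-epoxy triol
Product: 33 11,13-epoxy 12,6-lactone, via epoxy aldehyde 31 (not isolated), via lactol 32 (not isolated)
Conditions: TEMPO (0.2 equiv), PhI(OAc)2 (2.5 equiv), CH2Cl2, 23 °C
Reagents that add atoms: none
Why: TEMPO/PhI(OAc)2 oxidative lactonisation, in which the primary alcohol is oxidised first, the aldehyde is captured by the C6 hydroxyl on the same face as the side chain and the lactol is oxidised to the cis-fused γ-lactone, while the hindered secondary C9 alcohol is left.

Step 21
Reactants: 33 11,13-epoxy 12,6-lactone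
Product: 34 CNP0272644.1
Conditions: LiCl, AcOH, THF, 23 °C
Reagents that add atoms: lithium chloride, [Li+].[Cl-]
Why: Acid-assisted SN2 opening of the spiro-epoxide by chloride at the primary carbon C13 gives the chlorohydrin with the C11–O bond, and hence the C11 configuration (11R in the target), unchanged.

Compound list
1 | (S)-(+)-carvone, (5S)-2-methyl-5-(prop-1-en-2-yl)cyclohex-2-en-1-one | CC1=CC[C@@H](CC1=O)C(C)=C | starting material
2 | 10-hydroxycarvone, (5S)-5-(3-hydroxyprop-1-en-2-yl)-2-methylcyclohex-2-en-1-one | CC1=CC[C@@H](CC1=O)C(=C)CO | intermediate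
3 | 10-(tert-butyldiphenylsilyloxy)carvone, the O12-TBDPS ether of 2 | CC1=CC[C@@H](CC1=O)C(=C)CO[Si](c2ccccc2)(c2ccccc2)C(C)(C)C | intermediate
4 | 4,5-epoxy ketone: epoxide of the enone of 3, oxirane oxygen trans to the C7 side chain | O=C1[C@@]2(C)O[C@H]2C[C@H](C(=C)CO[Si](c3ccccc3)(c3ccccc3)C(C)(C)C)C1 | intermediate
5 | lithium enolate of 4 (C3–OLi, C3=C8) | [Li+].[O-]C1=C[C@@H](C(=C)CO[Si](c3ccccc3)(c3ccccc3)C(C)(C)C)C[C@@H]2O[C@]12C | intermediate
6 | hydroxy epoxy ketone: 4 with a hydroxyl on C8, trans to the C7 side chain | O=C1[C@@]2(C)O[C@H]2C[C@H](C(=C)CO[Si](c3ccccc3)(c3ccccc3)C(C)(C)C)[C@H]1O | intermediate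
7 | vinylmagnesium bromide | C=C[Mg]Br | starting material
8 | 3-vinyl epoxy diol: tertiary C3 carbinol with vinyl cis to the C7 side chain; O3, O8 and the oxirane oxygen on the opposite face | C=C[C@]1(O)[C@@]2(C)O[C@H]2C[C@H](C(=C)CO[Si](c3ccccc3)(c3ccccc3)C(C)(C)C)[C@H]1O | intermediate
9 | 3-vinyl cyclohexene diol: 8 without the oxirane oxygen (C4=C5) | C=C[C@]1(O)C(C)=CC[C@H](C(=C)CO[Si](c2ccccc2)(c2ccccc2)C(C)(C)C)[C@H]1O | intermediate
10 | 8-keto tertiary alcohol: the C8 ketone of 9 | C=C[C@]1(O)C(C)=CC[C@H](C(=C)CO[Si](c2ccccc2)(c2ccccc2)C(C)(C)C)C1=O | intermediate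
11 | 1-propynylmagnesium bromide | CC#C[Mg]Br | starting material
12 | 3-vinyl-8-propynyl diol: O3 and the propynyl group on one face; vinyl, O8 and the C7 side chain on the other | C=C[C@]1(O)C(C)=CC[C@H](C(=C)CO[Si](c2ccccc2)(c2ccccc2)C(C)(C)C)[C@@]1(O)C#CC | intermediate
13 | C6 tert-butyl peroxide of 12 (C6 configuration open) | C=C[C@]1(O)C(C)=CC(OOC(C)(C)C)[C@H](C(=C)CO[Si](c2ccccc2)(c2ccccc2)C(C)(C)C)[C@@]1(O)C#CC | intermediate
14 | 6-enone diol: the C6 ketone of 12 | C=C[C@]1(O)C(C)=CC(=O)[C@H](C(=C)CO[Si](c2ccccc2)(c2ccccc2)C(C)(C)C)[C@@]1(O)C#CC | intermediate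
15 | diethylboron chelate of 14 (O8–BEt2, boron coordinated to the C6 carbonyl) | C=C[C@]1(O)C(C)=CC(=O)[C@H](C(=C)CO[Si](c2ccccc2)(c2ccccc2)C(C)(C)C)[C@@]1(OB(CC)CC)C#CC | intermediate
16 | 3,6,8-triol: C6–OH cis to C8–OH and to the C7 side chain | C=C[C@]1(O)C(C)=C[C@H](O)[C@H](C(=C)CO[Si](c2ccccc2)(c2ccccc2)C(C)(C)C)[C@@]1(O)C#CC | intermediate
17 | 6-O-TBDPS diol: the O6-TBDPS ether of 16 | C=C[C@]1(O)C(C)=C[C@H](O[Si](c2ccccc2)(c2ccccc2)C(C)(C)C)[C@H](C(=C)CO[Si](c2ccccc2)(c2ccccc2)C(C)(C)C)[C@@]1(O)C#CC | intermediate
18 | cis-fused 2-methyl-7a-vinyl-tetrahydrobenzofuran-3a-ol (C3 = 7a, C8 = 3a); vinyl, O8–H, the C7 side chain and O6-TBDPS on one face, the dihydrofuran on the other | C=C[C@@]12OC(C)=C[C@]1(O)[C@@H](C(=C)CO[Si](c3ccccc3)(c3ccccc3)C(C)(C)C)[C@@H](O[Si](c3ccccc3)(c3ccccc3)C(C)(C)C)C=C2C | intermediate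
19 | potassium alkoxide of 18 | [K+].C=C[C@@]12OC(C)=C[C@]1([O-])[C@@H](C(=C)CO[Si](c3ccccc3)(c3ccccc3)C(C)(C)C)[C@@H](O[Si](c3ccccc3)(c3ccccc3)C(C)(C)C)C=C2C | intermediate
20 | potassium enolate (O8–K, C8=C9) of the oxygen-bridged cyclodecadienone | [K+].[O-]/C1=C/[C@]2(C)CC=C(O2)/C(C)=C\[C@H](O[Si](c3ccccc3)(c3ccccc3)C(C)(C)C)[C@@H]1C(=C)CO[Si](c3ccccc3)(c3ccccc3)C(C)(C)C | intermediate
21 | 9-hydroxy bridged cyclodecadienone: C8 ketone, (9S)-OH, (10S), C2=C3 enol ether bridged C3–O–C10, Z C4=C5 | O=C1[C@@H](C(=C)CO[Si](c3ccccc3)(c3ccccc3)C(C)(C)C)[C@H](/C=C(/C)C2=CC[C@](C)(O2)[C@@H]1O)O[Si](c3ccccc3)(c3ccccc3)C(C)(C)C | intermediate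
22 | 9-O-TES ketone: the O9-triethylsilyl ether of 21 | O=C1[C@@H](C(=C)CO[Si](c3ccccc3)(c3ccccc3)C(C)(C)C)[C@H](/C=C(/C)C2=CC[C@](C)(O2)[C@@H]1O[Si](CC)(CC)CC)O[Si](c3ccccc3)(c3ccccc3)C(C)(C)C | intermediate
23 | C1 tert-butyl peroxide of 22 (C1 configuration open) | O=C1[C@@H](C(=C)CO[Si](c3ccccc3)(c3ccccc3)C(C)(C)C)[C@H](/C=C(/C)C2=CC(OOC(C)(C)C)[C@](C)(O2)[C@@H]1O[Si](CC)(CC)CC)O[Si](c3ccccc3)(c3ccccc3)C(C)(C)C | intermediate
24 | furanone ketone: 22 with C1 as the 3(2H)-furanone carbonyl | O=C1[C@@H](C(=C)CO[Si](c3ccccc3)(c3ccccc3)C(C)(C)C)[C@H](/C=C(/C)C2=CC(=O)[C@](C)(O2)[C@@H]1O[Si](CC)(CC)CC)O[Si](c3ccccc3)(c3ccccc3)C(C)(C)C | intermediate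
25 | 8-alcohol: (8S)-alcohol of 24, O8 trans to O9 and cis to the C7 side chain | O[C@H]1[C@@H](C(=C)CO[Si](c3ccccc3)(c3ccccc3)C(C)(C)C)[C@H](/C=C(/C)C2=CC(=O)[C@](C)(O2)[C@@H]1O[Si](CC)(CC)CC)O[Si](c3ccccc3)(c3ccccc3)C(C)(C)C | intermediate
26 | angelic acid, (Z)-2-methylbut-2-enoic acid | C/C=C(/C)C(=O)O | starting material
27 | angelic 2,4,6-trichlorobenzoic mixed anhydride | C/C=C(/C)C(=O)OC(=O)c1c(Cl)cc(Cl)cc1Cl | intermediate
28 | 8-angelate: the O8-(Z)-2-methylbut-2-enoate of 25 | C/C=C(/C)C(=O)O[C@H]1[C@@H](C(=C)CO[Si](c3ccccc3)(c3ccccc3)C(C)(C)C)[C@H](/C=C(/C)C2=CC(=O)[C@](C)(O2)[C@@H]1O[Si](CC)(CC)CC)O[Si](c3ccccc3)(c3ccccc3)C(C)(C)C | intermediate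
29 | 6,9,12-triol: 28 without the three silyl groups | C/C=C(/C)C(=O)O[C@H]1[C@@H](C(=C)CO)[C@H](/C=C(/C)C2=CC(=O)[C@](C)(O2)[C@@H]1O)O | intermediate
30 | 11,13-epoxy triol: the spiro-epoxide of the side-chain alkene of 29, configured as C11 of the target | C/C=C(/C)C(=O)O[C@H]1[C@@H]([C@@]4(CO)CO4)[C@H](/C=C(/C)C2=CC(=O)[C@](C)(O2)[C@@H]1O)O | intermediate
31 | epoxy aldehyde: the C12 aldehyde of 30 | C/C=C(/C)C(=O)O[C@H]1[C@@H]([C@@]4(C=O)CO4)[C@H](/C=C(/C)C2=CC(=O)[C@](C)(O2)[C@@H]1O)O | intermediate
32 | lactol: the 6,12-hemiacetal of 31 (C12 configuration open) | C/C=C(/C)C(=O)O[C@H]1[C@@H]2[C@H](/C=C(/C)C3=CC(=O)[C@](C)(O3)[C@@H]1O)OC(O)[C@@]24CO4 | intermediate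
33 | 11,13-epoxy 12,6-lactone: cis-fused γ-lactone with the spiro-epoxide at C11 | C/C=C(/C)C(=O)O[C@H]1[C@@H]2[C@H](/C=C(/C)C3=CC(=O)[C@](C)(O3)[C@@H]1O)OC(=O)[C@@]24CO4 | intermediate
34 | CNP0272644.1, (6S,7S,8S,9R,10R,11R)-8-angeloyloxy-13-chloro-9,11-dihydroxy furanone-bridged 12,6-lactone | C/C=C(/C)C(=O)O[C@H]1[C@@H]2[C@H](/C=C(/C)C3=CC(=O)[C@](C)(O3)[C@@H]1O)OC(=O)[C@@]2(O)CCl | target

Total step count: 21
Longest linear sequence: 21 steps (from 1)

Steps most likely to fail

Step 13 (proposed new method). What may go wrong: C3–C8 cleaves without bond formation at C1 (closure through C5 to a six-membered ring, or protonation of the opened anion); the C3-to-C10 stereochemical relay is lost if the anion dissociates; the enolate expels the C10 oxygen. Fallback, known radical chemistry in place of the anionic shift: setting out from 18, the C8 alkoxy radical is generated photochemically (CeCl3, Bu4NCl, 400 nm light, MeCN). β-Scission of C3–C8 and 5-exo addition of the C1 radical terminus to C10 of the resulting β-alkoxy enone follow, and reduction and protonation of the α-keto radical give the ring-expanded ketone without the C9 hydroxyl F1. Kinetic deprotonation at the C9 methylene (KHMDS, THF, −78 °C) and the same oxaziridine bring the route back to 21.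

Step 15. What may go wrong: the delocalised allyl radical is captured at C5 or C3 and not at C1, or the electron-rich dienol ether is attacked at its double bond. Fallback, a two-electron route: setting out from 22, DDQ (1.1 equiv, CH2Cl2/pH 7 buffer, 0 °C) abstracts hydride from C1 and water captures the oxygen-stabilised cation to give the C1 allylic alcohol F2. Oxidation of this activated alcohol with MnO2 in CH2Cl2 returns the route at 24.

Step 16. What may go wrong: poor facial selectivity, with hydride entering from the inner face of the ring ketone. Fallback, inversion in place of retention at the ester stage: setting out from 24, the reduction is then run for the other epimer (a bulkier hydride if needed) to give the 8-epi alcohol F3. Mitsunobu esterification of F3 with 26 (PPh3, DIAD, toluene, 0 to 23 °C) inverts C8 and installs the angelate in one operation, returning the route at 28.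

Further compounds
F1 | step 13 | ring-expanded ketone without the C9 hydroxyl (9-deoxy-21) | O=C1[C@@H](C(=C)CO[Si](c3ccccc3)(c3ccccc3)C(C)(C)C)[C@H](/C=C(/C)C2=CC[C@](C)(O2)C1)O[Si](c3ccccc3)(c3ccccc3)C(C)(C)C
F2 | step 15 | C1 allylic alcohol of 22 (C1 configuration open) | O=C1[C@@H](C(=C)CO[Si](c3ccccc3)(c3ccccc3)C(C)(C)C)[C@H](/C=C(/C)C2=CC(O)[C@](C)(O2)[C@@H]1O[Si](CC)(CC)CC)O[Si](c3ccccc3)(c3ccccc3)C(C)(C)C
F3 | step 16 | 8-epi alcohol (C8 epimer of 25) | O[C@@H]1[C@@H](C(=C)CO[Si](c3ccccc3)(c3ccccc3)C(C)(C)C)[C@H](/C=C(/C)C2=CC(=O)[C@](C)(O2)[C@@H]1O[Si](CC)(CC)CC)O[Si](c3ccccc3)(c3ccccc3)C(C)(C)C
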